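**Plan**
- Retrosynthesis: the four benzyl ethers come off last, the benzylic CH2 on C2 of ring A is traced back to a ketone, and ring A is then cut at C3–C2 and C6–C1.
- Enabling feature: in ring A the run C3(OH)–C4(H)–C5(OMe)–C6(CH2Ar) is a 1,3-dioxygenated four-carbon diene. C1 (ethylene bridge) and C2 (benzylic carbon, ortho to the hydroxyl) are the two alkyne carbons of an aryl ynone.
- Diene half: the C6–CH2Ar bond comes from γ-alkylation of methyl acetoacetate, followed by the enol methyl ether and the silyl ketene acetal.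
- Ynone half: on ring B the diarylmethane bond (Grignard addition, ionic reduction), the aryl–bridge bond (Negishi coupling) and the alkyne–acyl bond (acyl Sonogashira coupling) are made in that order.
- Forward order: every other benzene ring is bought. Ring A is the only ring built, in the step that also joins the two halves, and C=O to CH2 and hydrogenolysis follow.
- Stereochemistry: the target has no stereocentre. Only the (3Z) geometry of the diene matters, and allylic strain in the deprotonation should set it.

Key step: step 10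

Remark: ring A is numbered C1 (bridge), C2 and C6 (benzyl groups), C3 (OH), C4 (H), C5 (OMe). The ketene acetal geometry of the diene and the configurations of the transient cycloadduct and quinone methide do not affect the product and are drawn as the mechanism suggests.

**Step 1**
Reactants: 1 methyl acetoacetate; 2 4-(benzyloxy)benzyl chloride
Product: 4 methyl 5-[4-(benzyloxy)phenyl]-3-oxopentanoate, via acetoacetate dianion 3 (not isolated)
Conditions: NaH, THF, 0 °C; n-BuLi, 0 °C; then 2, 0 °C to rt; 1 M HCl quench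
Reagents that add atoms: sodium hydride, [Na+].[H-]; n-butyllithium, [Li]CCCC (the metal ions stay only in 3)
Why: γ-Alkylation of an acetoacetate dianion, in which the more basic terminal carbanion attacks the reactive benzylic chloride by SN2, so the central carbon should stay unalkylated.

**Step 2**
Reactants: 4 methyl 5-[4-(benzyloxy)phenyl]-3-oxopentanoate
Product: 5 methyl (2E)-5-[4-(benzyloxy)phenyl]-3-methoxypent-2-enoate
Conditions: HC(OMe)3, H2SO4 (cat.), MeOH, rt to 50 °C
Reagents that add atoms: trimethyl orthoformate, COC(OC)OC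
Why: Acid-catalysed enol ether formation from a β-keto ester and an orthoformate, run under equilibrating conditions that should favour the conjugated (E)-enoate with methoxy trans to the ester.

**Step 3**
Reactants: 5 methyl (2E)-5-[4-(benzyloxy)phenyl]-3-methoxypent-2-enoate
Product: 7 (1Z,3Z)-5-[4-(benzyloxy)phenyl]-1,3-dimethoxy-1-(trimethylsilyloxy)penta-1,3-diene, via lithium dienolate 6 (not isolated)
Conditions: LiN(iPr)2, THF, −78 °C; Me3SiCl, −78 °C to rt; hexane, filtration under Ar, used crude
Reagents that add atoms: lithium diisopropylamide, [Li+].CC(C)[N-]C(C)C (lithium stays only in 6); chlorotrimethylsilane, C[Si](C)(C)Cl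
Why: Kinetic γ-deprotonation of a β-methoxy enoate and O-silylation is the standard way to vinylketene silyl acetals, and allylic 1,3-strain against the ester should turn the arylmethyl group away from C2 to give the (3Z) isomer, whose s-cis conformer is open.

**Step 4**
Reactants: 8 4-bromo-2-hydroxybenzaldehyde
Product: 9 2-(benzyloxy)-4-bromobenzaldehyde
Conditions: BnBr, K2CO3, DMF, rt
Reagents that add atoms: benzyl bromide, BrCc1ccccc1
Why: Williamson ether synthesis on an acidic salicylaldehyde phenol, leaving the aldehyde and the aryl bromide untouched.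

**Step 5**
Reactants: 9 2-(benzyloxy)-4-bromobenzaldehyde; 10 4-(benzyloxy)phenylmagnesium bromide (commercial THF solution)
Product: 11 rac-[2-(benzyloxy)-4-bromophenyl][4-(benzyloxy)phenyl]methanol
Conditions: THF, 0 °C; aq. NH4Cl
Reagents that add atoms: none
Why: Grignard 1,2-addition to an aromatic aldehyde is much faster at 0 °C than any exchange at the aryl bromide, and the new carbinol centre forms as a racemate that step 6 removes.

**Step 6**
Reactants: 11 rac-[2-(benzyloxy)-4-bromophenyl][4-(benzyloxy)phenyl]methanol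
Product: 12 2-(benzyloxy)-1-[4-(benzyloxy)benzyl]-4-bromobenzene
Conditions: Et3SiH, TFA, CH2Cl2, 0 °C
Reagents that add atoms: none
Why: Ionic hydrogenation, in which the benzhydrol ionises easily to a cation stabilised by one ortho and one para alkoxy group and the silane traps it, while aryl benzyl ethers and the bromide tolerate short contact with TFA at 0 °C.

**Step 7**
Reactants: 12 2-(benzyloxy)-1-[4-(benzyloxy)benzyl]-4-bromobenzene; 13 (4-bromobut-1-yn-1-yl)trimethylsilane
Product: 15 (4-{3-(benzyloxy)-4-[4-(benzyloxy)benzyl]phenyl}but-1-yn-1-yl)trimethylsilane, via homopropargylic zinc bromide 14 (not isolated)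
Conditions: 13, Zn dust, I2 (5 mol %), DMA, 80 °C; then 12, Pd(OAc)2 (2 mol %), SPhos (4 mol %), THF, 50 °C
Reagents that add atoms: zinc, [Zn] (stays only in 14)
Why: Negishi sp3–sp2 cross-coupling with a silyl-capped homopropargylic zinc reagent of a well-used type, where the bulky electron-rich phosphine favours reductive elimination over β-hydride elimination and the silyl cap keeps the alkyne out of the catalytic cycle.

**Step 8**
Reactants: 15 (4-{3-(benzyloxy)-4-[4-(benzyloxy)benzyl]phenyl}but-1-yn-1-yl)trimethylsilane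
Product: 16 2-(benzyloxy)-1-[4-(benzyloxy)benzyl]-4-(but-3-yn-1-yl)benzene
Conditions: K2CO3 (cat.), MeOH/THF, rt
Reagents that add atoms: none
Why: Base-catalysed protodesilylation of an alkynylsilane by methanol, to which the ethers and the diarylmethane are inert.

**Step 9**
Reactants: 16 2-(benzyloxy)-1-[4-(benzyloxy)benzyl]-4-(but-3-yn-1-yl)benzene; 17 4-(benzyloxy)benzoyl chloride
Product: 18 1-[4-(benzyloxy)phenyl]-5-{3-(benzyloxy)-4-[4-(benzyloxy)benzyl]phenyl}pent-2-yn-1-one
Conditions: PdCl2(PPh3)2 (2 mol %), CuI (4 mol %), Et3N (1.2 equiv), THF, rt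
Reagents that add atoms: none
Why: Acyl Sonogashira coupling of a terminal alkyne with an aroyl chloride gives the ynone at room temperature without a separate oxidation, and the near-stoichiometric amine should not isomerise the propargylic CH2.

**Step 10**
Reactants: 7 (1Z,3Z)-5-[4-(benzyloxy)phenyl]-1,3-dimethoxy-1-(trimethylsilyloxy)penta-1,3-diene; 18 1-[4-(benzyloxy)phenyl]-5-{3-(benzyloxy)-4-[4-(benzyloxy)benzyl]phenyl}pent-2-yn-1-one
Product: 21 [4-(benzyloxy)phenyl]{3-[4-(benzyloxy)benzyl]-2-(2-{3-(benzyloxy)-4-[4-(benzyloxy)benzyl]phenyl}ethyl)-6-hydroxy-4-methoxyphenyl}methanone, via cyclohexadiene cycloadduct 19 (not isolated), via aryl trimethylsilyl ether 20 (not isolated)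
Conditions: 7 (3 equiv), xylenes (2 M), sealed tube, Ar, 140 °C; then 1 M HCl, THF, rt
Reagents that add atoms: none
Why: This is a normal-electron-demand Diels–Alder reaction of a vinylketene silyl acetal with an acetylenic ketone, in which bonding of diene C4 to the ynone β-carbon (ring A C6–C1) should run well ahead of bonding of the acetal carbon to the α-carbon (C3–C2), the extreme being a Michael-type attack followed by ring closure, and either path leads to cyclohexa-1,4-diene 19. Compound 19 holds a methoxy group on the acetal carbon and a hydrogen on the opposite sp3 carbon, so 1,4-loss of methanol aromatises it to silyl ether 20, which dilute acid cleaves to phenol 21 with its hydroxyl hydrogen-bonded to the ketone. The closest known reaction type is the thermal benzannulation of 1-alkoxy-1-silyloxy-3-oxy dienes with alkynoates and ynones, internal alkynes included, to ortho-hydroxyaryl carbonyl compounds. Ring A closes as a six-membered carbocycle by an intermolecular [4+2] addition, and the two stereocentres of 19 vanish on aromatisation, so no stereocontrol is needed. The step needs regioselectivity, secured by matched polarity (largest donor coefficient at the arylmethyl-bearing C4, largest acceptor coefficient at the ynone β-carbon), and chemoselectivity for C≡C over C=O, secured by leaving out any Lewis acid. The (3Z) geometry puts the arylmethyl group on the outside of the s-cis diene, high concentration offsets the crowding of a terminally substituted diene against a disubstituted alkyne, and excess 7 allows for ketene acetal consumed by the liberated methanol.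

**Step 11**
Reactants: 21 the ring A ortho-hydroxy diaryl ketone from step 10
Product: 24 2,4-bis[4-(benzyloxy)benzyl]-3-(2-{3-(benzyloxy)-4-[4-(benzyloxy)benzyl]phenyl}ethyl)-5-methoxyphenol, via aryl ethyl carbonate 22 (not isolated), via ortho-quinone methide 23 (not isolated)
Conditions: ClCO2Et, Et3N, THF, 0 °C; filtration; NaBH4, THF/H2O, 0 °C to rt
Reagents that add atoms: ethyl chloroformate, CCOC(=O)Cl (its atoms stay only in 22)
Why: This is the known reduction of an ortho-acylphenol through its ethyl carbonate with NaBH4, in which hydride addition to the ketone is followed by carbonate migration to the benzylic oxygen, 1,4-elimination to 23 and conjugate hydride addition, all under basic conditions that leave benzyl ethers intact.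

**Step 12**
Reactants: 24 2,4-bis[4-(benzyloxy)benzyl]-3-(2-{3-(benzyloxy)-4-[4-(benzyloxy)benzyl]phenyl}ethyl)-5-methoxyphenol
Product: 25 2,4-bis(4-hydroxybenzyl)-3-{2-[3-hydroxy-4-(4-hydroxybenzyl)phenyl]ethyl}-5-methoxyphenol (CNP0207338.0)
Conditions: H2 (1 atm), 10% Pd/C, EtOAc/MeOH, rt
Reagents that add atoms: none
Why: Catalytic hydrogenolysis cleaves the four aryl benzyl ethers, while the diarylmethane C–C bonds, the methyl ether and the arenes are inert at 1 atm and room temperature.

**Compound list**
1 | methyl acetoacetate | COC(=O)CC(C)=O | starting material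
2 | 4-(benzyloxy)benzyl chloride | ClCc1ccc(OCc2ccccc2)cc1 | starting material
3 | acetoacetate dianion, sodium lithium salt (not isolated) | [Na+].[Li+].COC(=O)[CH-]C(=O)[CH2-] | intermediate
4 | methyl 5-[4-(benzyloxy)phenyl]-3-oxopentanoate | COC(=O)CC(=O)CCc1ccc(OCc2ccccc2)cc1 | intermediate
5 | methyl (2E)-5-[4-(benzyloxy)phenyl]-3-methoxypent-2-enoate | COC(=O)/C=C(/OC)CCc1ccc(OCc2ccccc2)cc1 | intermediate
6 | lithium dienolate of 5, same double-bond geometry as 7 (not isolated) | [Li+].CO/C([O-])=C/C(OC)=C/Cc1ccc(OCc2ccccc2)cc1 | intermediate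
7 | (1Z,3Z)-5-[4-(benzyloxy)phenyl]-1,3-dimethoxy-1-(trimethylsilyloxy)penta-1,3-diene | CO/C(O[Si](C)(C)C)=C/C(OC)=C/Cc1ccc(OCc2ccccc2)cc1 | intermediate
8 | 4-bromo-2-hydroxybenzaldehyde | O=Cc1ccc(Br)cc1O | starting material
9 | 2-(benzyloxy)-4-bromobenzaldehyde | O=Cc1ccc(Br)cc1OCc1ccccc1 | intermediate
10 | 4-(benzyloxy)phenylmagnesium bromide | Br[Mg]c1ccc(OCc2ccccc2)cc1 | starting material
11 | rac-[2-(benzyloxy)-4-bromophenyl][4-(benzyloxy)phenyl]methanol (racemate, no configuration drawn) | OC(c1ccc(OCc2ccccc2)cc1)c1ccc(Br)cc1OCc1ccccc1 | intermediate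
12 | 2-(benzyloxy)-1-[4-(benzyloxy)benzyl]-4-bromobenzene | Brc1ccc(Cc2ccc(OCc3ccccc3)cc2)c(OCc2ccccc2)c1 | intermediate
13 | (4-bromobut-1-yn-1-yl)trimethylsilane | C[Si](C)(C)C#CCCBr | starting material
14 | [4-(trimethylsilyl)but-3-yn-1-yl]zinc bromide (not isolated) | C[Si](C)(C)C#CCC[Zn]Br | intermediate
15 | (4-{3-(benzyloxy)-4-[4-(benzyloxy)benzyl]phenyl}but-1-yn-1-yl)trimethylsilane | C[Si](C)(C)C#CCCc1ccc(Cc2ccc(OCc3ccccc3)cc2)c(OCc2ccccc2)c1 | intermediate
16 | 2-(benzyloxy)-1-[4-(benzyloxy)benzyl]-4-(but-3-yn-1-yl)benzene | C#CCCc1ccc(Cc2ccc(OCc3ccccc3)cc2)c(OCc2ccccc2)c1 | intermediate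
17 | 4-(benzyloxy)benzoyl chloride | O=C(Cl)c1ccc(OCc2ccccc2)cc1 | starting material
18 | 1-[4-(benzyloxy)phenyl]-5-{3-(benzyloxy)-4-[4-(benzyloxy)benzyl]phenyl}pent-2-yn-1-one | O=C(C#CCCc1ccc(Cc2ccc(OCc3ccccc3)cc2)c(OCc2ccccc2)c1)c1ccc(OCc2ccccc2)cc1 | intermediate
19 | cyclohexa-1,4-diene cycloadduct, racemic, acetal methoxy cis to the arylmethyl group as expected for suprafacial addition (not isolated) | COC1=C[C@@](OC)(O[Si](C)(C)C)C(C(=O)c2ccc(OCc3ccccc3)cc2)=C(CCc2ccc(Cc3ccc(OCc4ccccc4)cc3)c(OCc3ccccc3)c2)[C@@H]1Cc1ccc(OCc2ccccc2)cc1 | intermediate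
20 | trimethylsilyl ether of 21 (not isolated) | COc1cc(O[Si](C)(C)C)c(C(=O)c2ccc(OCc3ccccc3)cc2)c(CCc2ccc(Cc3ccc(OCc4ccccc4)cc3)c(OCc3ccccc3)c2)c1Cc1ccc(OCc2ccccc2)cc1 | intermediate
21 | [4-(benzyloxy)phenyl]{3-[4-(benzyloxy)benzyl]-2-(2-{3-(benzyloxy)-4-[4-(benzyloxy)benzyl]phenyl}ethyl)-6-hydroxy-4-methoxyphenyl}methanone | COc1cc(O)c(C(=O)c2ccc(OCc3ccccc3)cc2)c(CCc2ccc(Cc3ccc(OCc4ccccc4)cc3)c(OCc3ccccc3)c2)c1Cc1ccc(OCc2ccccc2)cc1 | intermediate
22 | ethyl carbonate of 21 (not isolated) | CCOC(=O)Oc1cc(OC)c(Cc2ccc(OCc3ccccc3)cc2)c(CCc2ccc(Cc3ccc(OCc4ccccc4)cc3)c(OCc3ccccc3)c2)c1C(=O)c1ccc(OCc2ccccc2)cc1 | intermediate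
23 | ortho-quinone methide, aryl group drawn turned towards the carbonyl oxygen (not isolated) | O=C1C=C(OC)C(Cc2ccc(OCc3ccccc3)cc2)=C(CCc2ccc(Cc3ccc(OCc4ccccc4)cc3)c(OCc3ccccc3)c2)/C1=C/c1ccc(OCc2ccccc2)cc1 | intermediate
24 | 2,4-bis[4-(benzyloxy)benzyl]-3-(2-{3-(benzyloxy)-4-[4-(benzyloxy)benzyl]phenyl}ethyl)-5-methoxyphenol | COc1cc(O)c(Cc2ccc(OCc3ccccc3)cc2)c(CCc2ccc(Cc3ccc(OCc4ccccc4)cc3)c(OCc3ccccc3)c2)c1Cc1ccc(OCc2ccccc2)cc1 | intermediate
25 | 2,4-bis(4-hydroxybenzyl)-3-{2-[3-hydroxy-4-(4-hydroxybenzyl)phenyl]ethyl}-5-methoxyphenol | COc1cc(O)c(Cc2ccc(O)cc2)c(CCc2ccc(Cc3ccc(O)cc3)c(O)c2)c1Cc1ccc(O)cc1 | target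

**Step count**
- Total: 12 steps.
- Longest linear sequence: 9 steps (steps 4 to 12).
- The diene branch (steps 1 to 3) joins at step 10.

**Steps most likely to fail**

**Step 10.**
- Risk: the cycloaddition may be too slow, because a terminally substituted diene meets an alkyne that carries an alkyl chain and an aroyl group. Thermal decay or protodesilylation of the ketene acetal could then win.
- Fallback: the dienophile is made smaller and more electron-poor, and the aryl group is brought in after ring A exists. The fallback sets out from 16, also uses 7 and 10, and comes back at 24, so step 11 is bypassed.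
- Lithiation of 16 (n-BuLi, THF, −78 °C) and formylation with DMF should give 5-{3-(benzyloxy)-4-[4-(benzyloxy)benzyl]phenyl}pent-2-ynal F1.
- Heating F1 with 7 at 80 to 110 °C should give the formyl cycloadduct F2, which loses methanol to the silylated salicylaldehyde F3. Dilute acid then frees the ring A salicylaldehyde F4.
- Two equivalents of 10 should add to F4 to give the racemic ortho-hydroxybenzhydrol F5. Ionic hydrogenation (Et3SiH, TFA, CH2Cl2, −20 °C) of this doubly activated carbinol should give 24.

**Step 3.**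
- Risk: deprotonation may compete at the vinylic position, silylation may occur on carbon, the (3E) isomer with a blocked s-cis conformer may form, or the ketene acetal, which cannot be distilled, may hydrolyse on handling.

**Step 11.**
- Risk: hydride addition to a doubly ortho-substituted, electron-rich ketone may be slower than hydrolysis of the carbonate, which would only return the phenol.
- Fallback: the order of the last two operations is reversed, and the anionic reduction is replaced by a cationic one. The fallback sets out from 21 and comes back at 25.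
- Hydrogenolysis (H2, Pd/C, EtOAc/MeOH) should give the pentahydroxy ketone F6.
- Ionic hydrogenation (Et3SiH, TFA, rt) should then reduce the protonated ketone through the benzhydryl cation to CH2 and give 25 directly. With no benzyl ethers left, the acid cannot cause benzyl migration.

**Further compounds**
F1 | step 10 | 5-{3-(benzyloxy)-4-[4-(benzyloxy)benzyl]phenyl}pent-2-ynal | O=CC#CCCc1ccc(Cc2ccc(OCc3ccccc3)cc2)c(OCc2ccccc2)c1
F2 | step 10 | formyl cycloadduct, racemic, acetal methoxy cis to the arylmethyl group | COC1=C[C@@](OC)(O[Si](C)(C)C)C(C=O)=C(CCc2ccc(Cc3ccc(OCc4ccccc4)cc3)c(OCc3ccccc3)c2)[C@@H]1Cc1ccc(OCc2ccccc2)cc1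
F3 | step 10 | silylated salicylaldehyde | COc1cc(O[Si](C)(C)C)c(C=O)c(CCc2ccc(Cc3ccc(OCc4ccccc4)cc3)c(OCc3ccccc3)c2)c1Cc1ccc(OCc2ccccc2)cc1
F4 | step 10 | ring A salicylaldehyde, 3-[4-(benzyloxy)benzyl]-2-(2-{3-(benzyloxy)-4-[4-(benzyloxy)benzyl]phenyl}ethyl)-6-hydroxy-4-methoxybenzaldehyde | COc1cc(O)c(C=O)c(CCc2ccc(Cc3ccc(OCc4ccccc4)cc3)c(OCc3ccccc3)c2)c1Cc1ccc(OCc2ccccc2)cc1
F5 | step 10 | racemic ortho-hydroxybenzhydrol | COc1cc(O)c(C(O)c2ccc(OCc3ccccc3)cc2)c(CCc2ccc(Cc3ccc(OCc4ccccc4)cc3)c(OCc3ccccc3)c2)c1Cc1ccc(OCc2ccccc2)cc1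
F6 | step 11 | pentahydroxy ketone, {6-hydroxy-3-(4-hydroxybenzyl)-2-[2-(3-hydroxy-4-(4-hydroxybenzyl)phenyl)ethyl]-4-methoxyphenyl}(4-hydroxyphenyl)methanone | COc1cc(O)c(C(=O)c2ccc(O)cc2)c(CCc2ccc(Cc3ccc(O)cc3)c(O)c2)c1Cc1ccc(O)cc1
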